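Remark on the chemistry: ring A is numbered as in the target at every stage (C1 OH, C2 aryloxy, C3 Br, C4 OMe, C5 Br, C6 H), ring B is the 2,4-dibromophenyl ring (C1' on oxygen), and 1, 2 and 3 are taken as purchasable.

## Structural features

The target is an achiral diaryl ether in which ring A, a pentasubstituted benzene (C1 OH, C2 aryloxy, C3 Br, C4 OMe, C5 Br, C6 H), is joined through the oxygen on C2 to C1' of ring B, a 2,4-dibromophenyl group. There are no stereocentres, and the five substituents of ring A stand on five neighbouring carbons. The ether oxygen at C2 is flanked by the C1 hydroxyl and the C3 bromine on ring A and by the C2' bromine on ring B, so the C2–O bond is the most hindered bond in the molecule. The four aryl bromides are the fragile groups, since they rule out organolithium reagents, hydrogenolysis and the copper- or palladium-catalysed couplings normally used for diaryl ethers. The free phenol is oxidisable and is the strongest director on ring A, and once present it would send a further electrophile to C6. The real difficulty is therefore to form the congested C2–O bond without touching any C–Br bond and to place a bromine at C3, the carbon between two oxygen-bearing carbons. The key step exploits that C2 (aryloxy) and C3 (Br) are neighbours and that C4 beside them carries a methoxy group, so that C2 and C3 can be the two carbons of an aryne polarised by that group; C1 and C5, para and ortho to the same methoxy group, are then the activated positions left for the later steps.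

## Logic of the disconnections

12 to 10. The C1–O bond of 12 is traced back to the C1–C(formyl) bond of 10, with 11 as the link. An oxygen at C1 would direct bromine to C6, whereas a carbonyl at C1 is a meta director pointing to C5, so the oxygen must be installed last. The gain is that the phenol appears only in the final operation and needs no protecting group. The forward step must make the ring carbon, not the formyl hydrogen, migrate to oxygen in an aryl group that carries two bromines.

10 to 9. The C5–Br bond is cut. C5 is the one carbon on which the methoxy group (ortho), the ether oxygen (para) and the formyl group (meta) agree. The gain is a ring A with a single bromine, the one that the aryne step delivers. The forward step must stop at one bromine, leave ring B alone and not oxidise the aldehyde.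

9 to 7. The C1–C(formyl) bond is cut; 8 is the species present before work-up. C1 is para to the methoxy group, the best donor on ring A. The gain is a ring A bearing only the three contiguous substituents made in the key step. The forward step must distinguish C1 from C5, the other carbon activated by both oxygens.

7 to 2, 3 and 4. The C2–O and C3–Br bonds are cut together; 5 and 6 lie in between. Both bonds sit on adjacent carbons next to the methoxy-bearing carbon, so one aryne can carry both, and the hindered ether forms without a metal catalyst that could insert into C–Br bonds. The gain is the largest of the route: the whole framework falls into three purchasable pieces. The forward step needs addition at the aryne carbon remote from the methoxy group and bromine capture, not protonation, by the resulting aryl anion.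

4 to 1. The O–K bond is cut. Making the salt in the flask with a hydride base leaves no conjugate acid behind and saves the separate preparation and drying of a phenoxide salt. The demand is complete deprotonation before the aryne is released.

## Other disconnections considered

Alternative 1: The cut runs through ring A: the C4–C5 bond is opened and the ring is traced back to the racemic cyclobutenone A1, 4-(tert-butyldimethylsilyloxy)-3-(2,4-dibromophenoxy)-4-vinylcyclobut-2-en-1-one.
- Forward key step: heating A1 would open the four-membered ring (4π electrocyclic) to a dienylketene; 6π electrocyclisation would join the ketene carbon to the vinyl terminus, and tautomerisation would give A2, 4-(tert-butyldimethylsilyloxy)-3-(2,4-dibromophenoxy)phenol. The free hydroxyl of A2 is the future C4 oxygen. It would direct two brominations to C3 and C5; O-methylation and desilylation would finish.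
- In favour: every position of ring A is fixed by construction or by a phenol ortho director. On the placement of the two ring A bromines this is better than the chosen plan, whose C1/C5 discrimination rests on a difference in donor strength. It is metal-free, as is the chosen plan, which makes the two equal in sparing the ring B bromines.
- Against: A1 must be assembled from a squarate through an aryloxy cyclobutenedione, a vinyl-metal addition to the correct carbonyl and a silylation, all on sensitive four-membered rings. The hydroxyl to be methylated lies between two bromines.
- Comparison: structurally it builds a benzene ring that can be bought already oxygenated. Mechanistically the pericyclic cascade is dependable but needs temperatures above 100 °C. On step economy it should run to roughly twice the length of the chosen plan.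

Alternative 2: The cut is in ring B, at the C1'–C2' and C5'–C6' bonds.
- Forward key step: the ynol ether A3, 1-(benzyloxy)-2-(ethynyloxy)-4-(triisopropylsilyloxy)benzene, would add across C3 and C6 of the pyrone A4, 3,5-dibromo-2H-pyran-2-one. Loss of CO2 from the bridged lactone would give A5, 1-(benzyloxy)-2-(2,4-dibromophenoxy)-4-(triisopropylsilyloxy)benzene. Desilylation, phenol-directed dibromination at C3 and C5, O-methylation and a Lewis-acid debenzylation would follow.
- In favour: the 2',4'-dibromo pattern is written into the pyrone, the ether oxygen is carried by ring A throughout, and no metal is involved. On the hindered C–O bond it is the equal of the chosen plan. On the regiochemistry of the ring A bromines it is better, again through the free C4 hydroxyl.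
- Against: ring B with exactly this pattern is available as 1, so building it solves no problem of the target. A3 needs a trioxygenated benzene with three differentiated oxygens and a strong-base ethynylation. Ynol ethers are heat-sensitive while the cycloaddition needs heat. The oxygen-bearing alkyne carbon must bond to the bromine-bearing C3 of A4; this is expected from the polarities but is a requirement.
- Comparison: about ten steps against four, so the chosen plan is clearly better on step economy and on structural logic.

Alternative 3: The cut removes all four C–Br bonds.
- Forward key step: A6, (4-hydroxy-2-phenoxyphenyl) pivalate, would take up four equivalents of electrophilic bromine at C3, C5, C4' and C2' to give A7, [3,5-dibromo-2-(2,4-dibromophenoxy)-4-hydroxyphenyl] pivalate. O-methylation at C4 and ester cleavage would finish.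
- In favour: it is the most direct plan on paper and uses the cheapest reagents. C3 and C5 are both ortho to the free C4 hydroxyl, so on these two positions it is the equal of the chosen plan or better. After A6 it needs three steps, which is better than the chosen plan over that stretch.
- Against: four substitutions must stop cleanly at four, although ring B has a second ortho position (C6') and ring A a free C6. Under- and over-brominated congeners of this class are hard to separate. A6 requires acylation of the more hindered hydroxyl of its diol precursor, which means a protection detour. The hydroxyl to be methylated lies between two bromines, with an ester nearby that can migrate or cleave.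
- Comparison: the mechanism is the same electrophilic substitution as steps 2 and 3 of the chosen plan, but with far less control over number and position. The chosen plan brings the ring B bromines in with 1 and sets the C3 bromine by construction. Overall step count would be similar once A6 has been made.

Key step: step 1

## Route

Step 1
Reactants: 1 2,4-dibromophenol; 2 3-methoxy-2-(trimethylsilyl)phenyl trifluoromethanesulfonate; 3 tetrabromomethane
Product: 7 2-bromo-1-(2,4-dibromophenoxy)-3-methoxybenzene, via potassium 2,4-dibromophenoxide 4 (not isolated), via 3-methoxybenzyne 5 (not isolated), via 2-aryloxy-6-methoxyphenylpotassium 6 (not isolated)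
Conditions: 1, KH, THF, 0 °C; then 18-crown-6, KF, 3 (excess), slow addition of 2, 0 °C to rt, dark; H2O
Reagents that add atoms: none
Why: Three-component aryne coupling: fluoride removes the trimethylsilyl group of 2 and triflate departs, so that 5 is released slowly into a solution that already holds 4 and an excess of 3. Phenoxide 4 adds to the aryne carbon meta to the methoxy group, the more linear and more electrophilic end of the distorted triple bond, which places the negative charge of 6 on the carbon between the two oxygen-bearing carbons, where the inductive pull of the methoxy oxygen stabilises it; this sets the ether at C2. Arylpotassium 6 then attacks a bromine of 3 (halogen-philic substitution), which forms the C3–Br bond and releases tribromomethanide. The closest known reaction types are the fluoride-mediated O-arylation of phenols with ortho-silylaryl triflates and the three-component aryne couplings in which the adduct of a heteroatom nucleophile (amine, thiolate) is trapped by a polyhalomethane or perhaloarene as halogen donor; the phenoxide and CBr4 pair is the same sequence with different partners. No ring is closed and no stereocentre is formed. Two selectivities are required: the site of addition, secured by the methoxy group next to the triple bond, and bromine capture instead of protonation of 6, secured by forming 4 with a hydride (no conjugate acid remains), by a solvent without acidic C–H bonds (no acetonitrile) and by the excess of 3. No copper or palladium is present, so the aryl bromides of ring B and the new C3 bromine are not at risk.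

Step 2
Reactants: 7 2-bromo-1-(2,4-dibromophenoxy)-3-methoxybenzene
Product: 9 3-bromo-2-(2,4-dibromophenoxy)-4-methoxybenzaldehyde, via alpha-chlorobenzyl methyl ether 8 (not isolated)
Conditions: Cl2CHOMe, TiCl4, CH2Cl2, −20 to 0 °C; then ice water
Reagents that add atoms: dichloromethyl methyl ether, COC(Cl)Cl; water, O
Why: Rieche formylation (Friedel–Crafts attack on the TiCl4-activated dichloromethyl ether, then hydrolysis of 8): C1 is para to the methoxy group, the strongest donor, and that group can stay coplanar with ring A during attack, whereas attack at C5 would push it, already flanked by the C3 bromine, out of conjugation. Ring B carries two bromines and only a shared ether oxygen, so it should not compete.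

Step 3
Reactants: 9 3-bromo-2-(2,4-dibromophenoxy)-4-methoxybenzaldehyde
Product: 10 3,5-dibromo-2-(2,4-dibromophenoxy)-4-methoxybenzaldehyde
Conditions: Br2 (1.1 equiv), AcOH, 40 °C
Reagents that add atoms: bromine, BrBr
Why: Electrophilic aromatic bromination: C5 is ortho to the methoxy group, para to the ether oxygen and meta to the formyl group, so all three substituents direct to the same carbon, while C6 is ortho to the formyl group and meta to both oxygens. Ring B, with two bromines and no second donor, should stay untouched in the absence of a Lewis acid.

Step 4
Reactants: 10 3,5-dibromo-2-(2,4-dibromophenoxy)-4-methoxybenzaldehyde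
Product: 12 3,5-dibromo-2-(2,4-dibromophenoxy)-4-methoxyphenol, via aryl formate 11 (not isolated)
Conditions: mCPBA, CH2Cl2, 0 °C to rt; then MeOH, HCl (cat.), rt
Reagents that add atoms: 3-chloroperoxybenzoic acid, OOC(=O)c1cccc(Cl)c1
Why: Baeyer–Villiger oxidation of an aryl aldehyde (Dakin-type) followed by transesterification: the peracid adds to the formyl group and the ring carbon C1, assisted by the ortho aryloxy and para methoxy oxygens, migrates to oxygen to give formate 11, which methanol cleaves to the phenol. A peracid is used because the classical alkaline peroxide conditions need a free ortho or para hydroxyl; aryl bromides and both ethers are inert to it.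

## Compound list

1 | 2,4-dibromophenol | Oc1ccc(Br)cc1Br | starting material
2 | 3-methoxy-2-(trimethylsilyl)phenyl trifluoromethanesulfonate | COc1cccc(OS(=O)(=O)C(F)(F)F)c1[Si](C)(C)C | starting material
3 | tetrabromomethane | BrC(Br)(Br)Br | starting material
4 | potassium 2,4-dibromophenoxide (formed in the flask, not isolated) | [K+].[O-]c1ccc(Br)cc1Br | intermediate
5 | 3-methoxybenzyne, the aryne with the triple bond between the former silyl- and triflate-bearing carbons (not isolated) | COC1=CC=CC#C1 | intermediate
6 | [2-(2,4-dibromophenoxy)-6-methoxyphenyl]potassium (not isolated) | COc1cccc(Oc2ccc(Br)cc2Br)c1[K] | intermediate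
7 | 2-bromo-1-(2,4-dibromophenoxy)-3-methoxybenzene | COc1cccc(Oc2ccc(Br)cc2Br)c1Br | intermediate
8 | 2-bromo-4-[chloro(methoxy)methyl]-3-(2,4-dibromophenoxy)-1-methoxybenzene, racemic (not isolated) | COC(Cl)c1ccc(OC)c(Br)c1Oc1ccc(Br)cc1Br | intermediate
9 | 3-bromo-2-(2,4-dibromophenoxy)-4-methoxybenzaldehyde | COc1ccc(C=O)c(Oc2ccc(Br)cc2Br)c1Br | intermediate
10 | 3,5-dibromo-2-(2,4-dibromophenoxy)-4-methoxybenzaldehyde | COc1c(Br)cc(C=O)c(Oc2ccc(Br)cc2Br)c1Br | intermediate
11 | [3,5-dibromo-2-(2,4-dibromophenoxy)-4-methoxyphenyl] formate (not isolated) | COc1c(Br)cc(OC=O)c(Oc2ccc(Br)cc2Br)c1Br | intermediate
12 | 3,5-dibromo-2-(2,4-dibromophenoxy)-4-methoxyphenol (CNP0140065.0) | COc1c(Br)cc(O)c(Oc2ccc(Br)cc2Br)c1Br | target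

## Step count and least certain steps

Total step count: 4. Longest linear sequence: 4 steps (from 1 or 2 to 12).

Step 1 (key step). The aryl anion 6 may be protonated before it reaches bromine, through traces of water or through free 1 if deprotonation is incomplete; this would give the ether without the C3 bromine. Bromine may also pass directly from 3 to 4, consuming the nucleophile by ring bromination. Tribromomethanide may decay to dibromocarbene, which can attack 4. The fallback gives up the aryne and sets out from 1. The purchasable arene 2-bromo-1-fluoro-3-methoxybenzene F1 is formylated para to its methoxy group (Cl2CHOMe, TiCl4), and this Rieche formylation of F1 should give 3-bromo-2-fluoro-4-methoxybenzaldehyde F2. Compound 1 and K2CO3 in DMF at about 100 °C then displace the fluoride of F2, which is activated by the ortho formyl group, in a nucleophilic aromatic substitution; the bromine of F2, meta to the formyl group and a poorer leaving group, should stay. This returns to the route at 9 and continues with step 3.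

Step 2. Regiocontrol may be lost through attack at C5 (ortho to methoxy, para to the ether oxygen) in competition with C1. Binding of TiCl4 to the methoxy oxygen would weaken that group as a donor and make this worse. The fallback inverts the order of the two electrophiles and sets out from 7. If C5 proves the intrinsically preferred site, NBS in MeCN should give 1,3-dibromo-4-(2,4-dibromophenoxy)-2-methoxybenzene F3. Rieche formylation of F3 can then go only to C1, the single remaining position activated by oxygen, and the route is rejoined at 10. If neither order is selective, 9 is reached without any choice between C1 and C5 by the substitution route described under step 1.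

Step 3. Bromination may be slow on a ring that already carries a formyl group and a bromine, and forcing it may start bromination of ring B or oxidation of the aldehyde. The fallback moves the oxidation forward and sets out from 9. Treatment of 9 with mCPBA should give [3-bromo-2-(2,4-dibromophenoxy)-4-methoxyphenyl] formate F4, and methanolysis of F4 should give 3-bromo-2-(2,4-dibromophenoxy)-4-methoxyphenol F5. Pivaloyl chloride and pyridine should convert F5 into [3-bromo-2-(2,4-dibromophenoxy)-4-methoxyphenyl] 2,2-dimethylpropanoate F6. The acyloxy group of F6 is only a weak donor, so NBS in MeCN should brominate C5, ortho to the methoxy group and para to the ether oxygen, on a ring free of the formyl group. This should give [3,5-dibromo-2-(2,4-dibromophenoxy)-4-methoxyphenyl] 2,2-dimethylpropanoate F7, and NaOMe in MeOH removes the ester of F7 to arrive at 12.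

Step 4. The formyl hydrogen may migrate in place of the ring carbon, which would lead to the benzoic acid. The migrating aryl group carries two bromines, and its para methoxy group is twisted out of conjugation by them. Addition of the peracid to the hindered aldehyde may also be slow. The fallback replaces the formyl hydrogen by a methyl group and sets out from 10. MeMgBr in THF at −78 °C should add to the aldehyde without exchanging aryl bromides and give racemic 1-[3,5-dibromo-2-(2,4-dibromophenoxy)-4-methoxyphenyl]ethanol F8. Dess–Martin periodinane should oxidise F8 to 1-[3,5-dibromo-2-(2,4-dibromophenoxy)-4-methoxyphenyl]ethanone F9. Baeyer–Villiger oxidation of F9 with trifluoroperacetic acid, in which methyl is a far poorer migrating group than aryl, should give [3,5-dibromo-2-(2,4-dibromophenoxy)-4-methoxyphenyl] acetate F10, and K2CO3 in MeOH cleaves F10 to give 12.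

## Further compounds

F1 | step 1 | 2-bromo-1-fluoro-3-methoxybenzene | COc1cccc(F)c1Br
F2 | step 1 | 3-bromo-2-fluoro-4-methoxybenzaldehyde | COc1ccc(C=O)c(F)c1Br
F3 | step 2 | 1,3-dibromo-4-(2,4-dibromophenoxy)-2-methoxybenzene | COc1c(Br)ccc(Oc2ccc(Br)cc2Br)c1Br
F4 | step 3 | [3-bromo-2-(2,4-dibromophenoxy)-4-methoxyphenyl] formate | COc1ccc(OC=O)c(Oc2ccc(Br)cc2Br)c1Br
F5 | step 3 | 3-bromo-2-(2,4-dibromophenoxy)-4-methoxyphenol | COc1ccc(O)c(Oc2ccc(Br)cc2Br)c1Br
F6 | step 3 | [3-bromo-2-(2,4-dibromophenoxy)-4-methoxyphenyl] 2,2-dimethylpropanoate | COc1ccc(OC(=O)C(C)(C)C)c(Oc2ccc(Br)cc2Br)c1Br
F7 | step 3 | [3,5-dibromo-2-(2,4-dibromophenoxy)-4-methoxyphenyl] 2,2-dimethylpropanoate | COc1c(Br)cc(OC(=O)C(C)(C)C)c(Oc2ccc(Br)cc2Br)c1Br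
F8 | step 4 | 1-[3,5-dibromo-2-(2,4-dibromophenoxy)-4-methoxyphenyl]ethanol (racemic) | COc1c(Br)cc(C(C)O)c(Oc2ccc(Br)cc2Br)c1Br
F9 | step 4 | 1-[3,5-dibromo-2-(2,4-dibromophenoxy)-4-methoxyphenyl]ethanone | COc1c(Br)cc(C(C)=O)c(Oc2ccc(Br)cc2Br)c1Br
F10 | step 4 | [3,5-dibromo-2-(2,4-dibromophenoxy)-4-methoxyphenyl] acetate | COc1c(Br)cc(OC(C)=O)c(Oc2ccc(Br)cc2Br)c1Br
A1 | alternative 1 | 4-(tert-butyldimethylsilyloxy)-3-(2,4-dibromophenoxy)-4-vinylcyclobut-2-en-1-one (racemic) | C=CC1(O[Si](C)(C)C(C)(C)C)C(=O)C=C1Oc1ccc(Br)cc1Br
A2 | alternative 1 | 4-(tert-butyldimethylsilyloxy)-3-(2,4-dibromophenoxy)phenol | Oc1ccc(O[Si](C)(C)C(C)(C)C)c(Oc2ccc(Br)cc2Br)c1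
A3 | alternative 2 | 1-(benzyloxy)-2-(ethynyloxy)-4-(triisopropylsilyloxy)benzene | C#COc1cc(O[Si](C(C)C)(C(C)C)C(C)C)ccc1OCc1ccccc1
A4 | alternative 2 | 3,5-dibromo-2H-pyran-2-one | O=C1OC=C(Br)C=C1Br
A5 | alternative 2 | 1-(benzyloxy)-2-(2,4-dibromophenoxy)-4-(triisopropylsilyloxy)benzene | Brc1ccc(Oc2cc(O[Si](C(C)C)(C(C)C)C(C)C)ccc2OCc2ccccc2)c(Br)c1
A6 | alternative 3 | (4-hydroxy-2-phenoxyphenyl) 2,2-dimethylpropanoate | CC(C)(C)C(=O)Oc1ccc(O)cc1Oc1ccccc1
A7 | alternative 3 | [3,5-dibromo-2-(2,4-dibromophenoxy)-4-hydroxyphenyl] 2,2-dimethylpropanoate | CC(C)(C)C(=O)Oc1cc(Br)c(O)c(Br)c1Oc1ccc(Br)cc1Br
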